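**Retrosynthetic overview**

1. Feature used: in the oxolane ring O1–C7–C8–C8'–C9' (lignan locants; C9 is the CH2OH carbon on C8), C8' carries the carbinol C7'(OH)–catechol and is bonded to the ether carbon C9'. The oxygens on C7' and C9' are therefore 1,3-related across C8', a masked β-oxygenated aryl ketone, which is read as an isoxazoline.
2. Target ⇒ (O-debenzylation, C7' ketone reduction, C9' deoxygenation, N–O cleavage) ⇒ cis-fused furo-isoxazoline 16.
3. 16 ⇒ [3+2] cycloaddition of aryl nitrile oxide 15 (from aldehyde 12 via 13 and 14) across the enol ether C8'=C9' of 2,3-dihydrofuran 11, forming C8'–C7' and C9'–O.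
4. 11 ⇒ cycloisomerisation of anti-homopropargylic alcohol 10 (O1–C9'); 10 ⇒ allenylzinc addition of (S)-mesylate 6 to aldehyde 7 (C7–C8, both stereocentres); 6 ⇒ ynone 4 by asymmetric transfer hydrogenation.
5. Ring order: the oxolane is closed first (step 6); the isoxazoline is annulated onto it (step 9) and opened again (step 10).

Key step: step 9

Assumption: Weinreb amide 1 is taken as a catalogue compound (otherwise one step from benzyloxyacetyl chloride and N,O-dimethylhydroxylamine hydrochloride).

**Route**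

Step 1
Reactants: 1 2-(benzyloxy)-N-methoxy-N-methylacetamide; 2 trimethylsilylacetylene
Product: 4 1-(benzyloxy)-4-(trimethylsilyl)but-3-yn-2-one, via lithium (trimethylsilyl)acetylide 3 (not isolated)
Conditions: 2, n-BuLi, THF, −78 °C; then 1, −78 → 0 °C; aq. NH4Cl
Reagents that add atoms: none
Why: Weinreb ketone synthesis; the chelated tetrahedral adduct of the acetylide persists until the quench, so addition should stop at the ynone.

Step 2
Reactants: 4 1-(benzyloxy)-4-(trimethylsilyl)but-3-yn-2-one
Product: 5 (S)-1-(benzyloxy)-4-(trimethylsilyl)but-3-yn-2-ol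
Conditions: Ru[(1R,2R)-TsNCH(Ph)CH(Ph)NH](p-cymene) (2 mol%), i-PrOH, rt
Reagents that add atoms: none
Why: Noyori asymmetric transfer hydrogenation of an alkynyl ketone; the alkynyl group takes the place normally held by an aryl group beside the arene ligand, so the (R,R)-catalyst should give the carbinol that is (S) here (CH2OBn outranks the alkynyl carbon), and the base-free amido complex avoids conjugate addition to the ynone.

Step 3
Reactants: 5 (S)-1-(benzyloxy)-4-(trimethylsilyl)but-3-yn-2-ol
Product: 6 (S)-1-(benzyloxy)-4-(trimethylsilyl)but-3-yn-2-yl methanesulfonate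
Conditions: MsCl, Et3N, CH2Cl2, −78 → 0 °C
Reagents that add atoms: methanesulfonyl chloride, CS(=O)(=O)Cl
Why: O-sulfonylation of a secondary propargylic alcohol; no bond to the stereocentre is broken, so the configuration is retained.

Step 4
Reactants: 6 (S)-1-(benzyloxy)-4-(trimethylsilyl)but-3-yn-2-yl methanesulfonate; 7 4-(benzyloxy)-3-methoxybenzaldehyde
Product: 9 (1S,2R)-1-[4-(benzyloxy)-3-methoxyphenyl]-2-[(benzyloxy)methyl]-4-(trimethylsilyl)but-3-yn-1-ol, via allenylzinc 8 (not isolated)
Conditions: Pd(OAc)2 (5 mol%), PPh3 (5 mol%), Et2Zn (3 equiv), THF, −78 → −20 °C; aq. NH4Cl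
Reagents that add atoms: none
Why: Marshall propargylation; zerovalent palladium formed in the flask displaces the mesylate anti (SN2'), the allenylpalladium transmetalates to allenylzinc 8, and 8 adds to the aldehyde through a cyclic SE2' transition state, so C8 (R) is set by chirality transfer from 6 with net inversion and C7 (S) by the anti preference of that transition state (aldehyde aryl group turned away from the CH2OBn-bearing allene terminus).

Step 5
Reactants: 9 (1S,2R)-1-[4-(benzyloxy)-3-methoxyphenyl]-2-[(benzyloxy)methyl]-4-(trimethylsilyl)but-3-yn-1-ol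
Product: 10 (1S,2R)-1-[4-(benzyloxy)-3-methoxyphenyl]-2-[(benzyloxy)methyl]but-3-yn-1-ol
Conditions: K2CO3 (cat.), MeOH, rt
Reagents that add atoms: none
Why: Base-catalysed methanolysis of the alkynyl C–Si bond; the carbinol, the benzyl ethers and both stereocentres are inert to it.

Step 6
Reactants: 10 (1S,2R)-1-[4-(benzyloxy)-3-methoxyphenyl]-2-[(benzyloxy)methyl]but-3-yn-1-ol
Product: 11 (2S,3R)-2-[4-(benzyloxy)-3-methoxyphenyl]-3-[(benzyloxy)methyl]-2,3-dihydrofuran
Conditions: Mo(CO)6 (30 mol%), Et3N, Et2O, hν (350 nm), rt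
Reagents that add atoms: none
Why: Molybdenum-catalysed alkynol cycloisomerisation (vinylidene pathway, formal 5-endo-dig); the C7 hydroxyl attacks the terminal alkyne carbon C9' and protodemetalation gives the endocyclic enol ether C8'=C9', while the amine medium protects the acid-sensitive product and leaves C7 and C8 untouched.

Step 7
Reactants: 12 3,4-bis(benzyloxy)benzaldehyde
Product: 13 (E)-3,4-bis(benzyloxy)benzaldehyde oxime
Conditions: NH2OH·HCl, NaOAc, EtOH/H2O, rt
Reagents that add atoms: hydroxylamine hydrochloride, NO.Cl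
Why: Oxime condensation of an aromatic aldehyde, which should give the (E)-aldoxime.

Step 8
Reactants: 13 (E)-3,4-bis(benzyloxy)benzaldehyde oxime
Product: 14 (Z)-3,4-bis(benzyloxy)-N-hydroxybenzimidoyl chloride
Conditions: NCS, DMF, rt; extractive work-up, used crude
Reagents that add atoms: N-chlorosuccinimide, O=C1CCC(=O)N1Cl
Why: Chlorination of an aldoxime to the hydroximoyl chloride; it is done apart from 11 so that the enol ether never meets electrophilic chlorine or HCl.

Step 9
Reactants: 11 (2S,3R)-2-[4-(benzyloxy)-3-methoxyphenyl]-3-[(benzyloxy)methyl]-2,3-dihydrofuran; 14 (Z)-3,4-bis(benzyloxy)-N-hydroxybenzimidoyl chloride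
Product: 16 (3aR,4R,5S,6aS)-3-[3,4-bis(benzyloxy)phenyl]-5-[4-(benzyloxy)-3-methoxyphenyl]-4-[(benzyloxy)methyl]-3a,4,5,6a-tetrahydrofuro[3,2-d]isoxazole (cis-fused; isoxazoline O1 and ring O6 both on C6a), via 3,4-bis(benzyloxy)benzonitrile oxide 15 (not isolated)
Conditions: 11 (1 equiv), 14 (2 equiv), Et3N (syringe pump), CH2Cl2, 0 °C → rt
Reagents that add atoms: none
Why: Et3N dehydrochlorinates 14 to nitrile oxide 15, which adds to the electron-rich enol ether C8'=C9' of 11 in a concerted, asynchronous Huisgen [3+2] cycloaddition; the closest known reaction type is the addition of aryl nitrile oxides to 2,3-dihydrofuran to give 5-alkoxy-2-isoxazolines. The isoxazoline ring is closed intermolecularly, with C8'–C7' and C9'–O formed on the same face of the olefin, so the ring fusion can only be cis. The dipole carbon should bond to C8' and the dipole oxygen to the acetal carbon C9', because the enol ether HOMO has its larger coefficient at the β-carbon C8'. The new stereocentre C8' (3aR) and the temporary one at C9' (6aS) are set by approach of the dipole to the face opposite the C8 benzyloxymethyl group, which stands directly beside the carbon that receives the bulky aryl-bearing terminus; the C7 aryl group on the other face is one atom further off and faces only the small oxygen terminus. The step therefore needs face selectivity, secured by the C8 substituent, and suppression of furoxan formation, secured by slow generation of 15 from an excess of 14.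

Step 10
Reactants: 16 (3aR,4R,5S,6aS)-cycloadduct
Product: 18 [3,4-bis(benzyloxy)phenyl][(3S,4R,5S)-5-[4-(benzyloxy)-3-methoxyphenyl]-4-[(benzyloxy)methyl]-2-hydroxytetrahydrofuran-3-yl]methanone (anomeric mixture at C2), via ketimine 17 (not isolated)
Conditions: Raney Ni (W-2), H2 (1 atm), B(OH)3, MeOH/THF/H2O, rt
Reagents that add atoms: water, O
Why: Hydrogenolysis of the isoxazoline N–O bond gives the β-hydroxy imine 17, which the boric acid-buffered medium hydrolyses to the aryl ketone while the released oxygen stays on C9' as the lactol; C8' is enolisable, but its trans relation to the C8 substituent is the thermodynamically favoured one, and the benzyl ethers should survive brief exposure at room temperature and 1 atm.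

Step 11
Reactants: 18 keto-lactol
Product: 19 [3,4-bis(benzyloxy)phenyl][(3S,4R,5S)-5-[4-(benzyloxy)-3-methoxyphenyl]-4-[(benzyloxy)methyl]tetrahydrofuran-3-yl]methanone
Conditions: Et3SiH (5 equiv), BF3·OEt2 (2 equiv), CH2Cl2, −78 → −40 °C; aq. NaHCO3
Reagents that add atoms: none
Why: Ionic hydrogenation of a lactol; BF3 ionises the C9' hydroxyl to the cyclic oxocarbenium ion, which the silane reduces at low temperature, where the conjugated aryl ketone and the C7 benzylic ether should remain untouched.

Step 12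
Reactants: 19 keto-oxolane
Product: 20 (R)-[3,4-bis(benzyloxy)phenyl][(3S,4R,5S)-5-[4-(benzyloxy)-3-methoxyphenyl]-4-[(benzyloxy)methyl]tetrahydrofuran-3-yl]methanol
Conditions: Zn(BH4)2, Et2O, −78 → −20 °C; aq. NH4Cl
Reagents that add atoms: none
Why: 1,3-Chelation-controlled reduction (Cram cyclic model); zinc bridges the carbonyl oxygen and ring O1 in a six-membered chelate through C8' and C9', and hydride enters anti to ring carbon C8, the same face the Felkin–Anh model predicts with C8 as the large group, which should give the (R)-carbinol at C7'.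

Step 13
Reactants: 20 tetrabenzyl ether
Product: 21 4-[(R)-hydroxy[(3S,4R,5S)-5-(4-hydroxy-3-methoxyphenyl)-4-(hydroxymethyl)tetrahydrofuran-3-yl]methyl]benzene-1,2-diol (CNP0197133.1)
Conditions: H2 (1 atm), Pd/C (10 wt% Pd), EtOAc/MeOH, rt; stopped after uptake of 4 equiv H2
Reagents that add atoms: none
Why: Hydrogenolysis of the three aryl benzyl ethers and the primary alkyl benzyl ether under neutral conditions, which should be cleaved before the benzylic C7'–OH or the benzylic C7–O1 ring bond is attacked; no stereocentre is involved.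

**Compound list**

1 | 2-(benzyloxy)-N-methoxy-N-methylacetamide | CON(C)C(=O)COCc1ccccc1 | starting material
2 | trimethylsilylacetylene | C#C[Si](C)(C)C | starting material
3 | lithium (trimethylsilyl)acetylide | [Li]C#C[Si](C)(C)C | intermediate
4 | 1-(benzyloxy)-4-(trimethylsilyl)but-3-yn-2-one | O=C(COCc1ccccc1)C#C[Si](C)(C)C | intermediate
5 | (S)-1-(benzyloxy)-4-(trimethylsilyl)but-3-yn-2-ol | O[C@H](COCc1ccccc1)C#C[Si](C)(C)C | intermediate
6 | (S)-1-(benzyloxy)-4-(trimethylsilyl)but-3-yn-2-yl methanesulfonate | CS(=O)(=O)O[C@H](COCc1ccccc1)C#C[Si](C)(C)C | intermediate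
7 | 4-(benzyloxy)-3-methoxybenzaldehyde (O-benzylvanillin) | COc1cc(C=O)ccc1OCc1ccccc1 | starting material
8 | ethyl[4-(benzyloxy)-1-(trimethylsilyl)buta-1,2-dienyl]zinc, axial configuration as formed by anti SN2' displacement of the mesylate | C[Si](C)(C)C([Zn]CC)=[C@]=C([H])COCc1ccccc1 | intermediate
9 | (1S,2R)-1-[4-(benzyloxy)-3-methoxyphenyl]-2-[(benzyloxy)methyl]-4-(trimethylsilyl)but-3-yn-1-ol | COc1cc([C@@H](O)[C@@H](COCc2ccccc2)C#C[Si](C)(C)C)ccc1OCc1ccccc1 | intermediate
10 | (1S,2R)-1-[4-(benzyloxy)-3-methoxyphenyl]-2-[(benzyloxy)methyl]but-3-yn-1-ol | COc1cc([C@@H](O)[C@@H](COCc2ccccc2)C#C)ccc1OCc1ccccc1 | intermediate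
11 | (2S,3R)-2-[4-(benzyloxy)-3-methoxyphenyl]-3-[(benzyloxy)methyl]-2,3-dihydrofuran (trans) | COc1cc([C@H]2OC=C[C@@H]2COCc2ccccc2)ccc1OCc1ccccc1 | intermediate
12 | 3,4-bis(benzyloxy)benzaldehyde | O=Cc1ccc(OCc2ccccc2)c(OCc2ccccc2)c1 | starting material
13 | (E)-3,4-bis(benzyloxy)benzaldehyde oxime | O/N=C/c1ccc(OCc2ccccc2)c(OCc2ccccc2)c1 | intermediate
14 | (Z)-3,4-bis(benzyloxy)-N-hydroxybenzimidoyl chloride | O/N=C(\Cl)c1ccc(OCc2ccccc2)c(OCc2ccccc2)c1 | intermediate
15 | 3,4-bis(benzyloxy)benzonitrile oxide | [O-][N+]#Cc1ccc(OCc2ccccc2)c(OCc2ccccc2)c1 | intermediate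
16 | (3aR,4R,5S,6aS)-3-[3,4-bis(benzyloxy)phenyl]-5-[4-(benzyloxy)-3-methoxyphenyl]-4-[(benzyloxy)methyl]-3a,4,5,6a-tetrahydrofuro[3,2-d]isoxazole | COc1cc([C@H]2O[C@H]3ON=C(c4ccc(OCc5ccccc5)c(OCc5ccccc5)c4)[C@H]3[C@@H]2COCc2ccccc2)ccc1OCc1ccccc1 | intermediate
17 | N-unsubstituted ketimine of 18 (2-hydroxyoxolane bearing C(=NH)Ar at C3) | COc1cc([C@H]2OC(O)[C@@H](C(=N)c3ccc(OCc4ccccc4)c(OCc4ccccc4)c3)[C@@H]2COCc2ccccc2)ccc1OCc1ccccc1 | intermediate
18 | [3,4-bis(benzyloxy)phenyl][(3S,4R,5S)-5-[4-(benzyloxy)-3-methoxyphenyl]-4-[(benzyloxy)methyl]-2-hydroxytetrahydrofuran-3-yl]methanone (anomeric mixture) | COc1cc([C@H]2OC(O)[C@@H](C(=O)c3ccc(OCc4ccccc4)c(OCc4ccccc4)c3)[C@@H]2COCc2ccccc2)ccc1OCc1ccccc1 | intermediate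
19 | [3,4-bis(benzyloxy)phenyl][(3S,4R,5S)-5-[4-(benzyloxy)-3-methoxyphenyl]-4-[(benzyloxy)methyl]tetrahydrofuran-3-yl]methanone | COc1cc([C@H]2OC[C@@H](C(=O)c3ccc(OCc4ccccc4)c(OCc4ccccc4)c3)[C@@H]2COCc2ccccc2)ccc1OCc1ccccc1 | intermediate
20 | (R)-[3,4-bis(benzyloxy)phenyl][(3S,4R,5S)-5-[4-(benzyloxy)-3-methoxyphenyl]-4-[(benzyloxy)methyl]tetrahydrofuran-3-yl]methanol | COc1cc([C@H]2OC[C@@H]([C@@H](O)c3ccc(OCc4ccccc4)c(OCc4ccccc4)c3)[C@@H]2COCc2ccccc2)ccc1OCc1ccccc1 | intermediate
21 | 4-[(R)-hydroxy[(3S,4R,5S)-5-(4-hydroxy-3-methoxyphenyl)-4-(hydroxymethyl)tetrahydrofuran-3-yl]methyl]benzene-1,2-diol | COc1cc([C@H]2OC[C@@H]([C@@H](O)c3ccc(O)c(O)c3)[C@@H]2CO)ccc1O | target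

**Step count and risks**

Total steps: 13. Longest linear sequence: 11 (steps 1–6 and 9–13, from 1 to 21); the nitrile oxide branch (steps 7–8) joins at step 9.

Step 9 (key cycloaddition). The facial discrimination may be incomplete, because the C7 aryl group shields the face opposite to the C8 benzyloxymethyl group, so addition syn to that group can compete; dimerisation of the dipole can also consume 15. Fallback: C8' is set by thermodynamic rather than kinetic control. The fallback sets out from 11 (with 14). The syn-face cycloadduct, the (3aS,4R,5S,6aR)-diastereomer of 16 F1, is not separated but taken through the step 10 conditions. N–O hydrogenolysis gives its ketimine F2, which hydrolyses to the 8'-epimeric keto-lactol F3. In F3, C8' is the central carbon of a masked β-keto aldehyde (ring–chain tautomerism), so catalytic DBU in THF at room temperature should equilibrate it to the all-trans isomer. The route is rejoined at 18.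

Step 11 (lactol deoxygenation). The oxocarbenium ion may lose the acidified C8' proton faster than it captures hydride, giving the 4-aroyl-2,3-dihydrofuran; ionic reduction of the aryl ketone or Lewis-acid ionisation of the benzylic C7–O1 bond may also intrude. Fallback: the oxocarbenium ion is avoided and the oxolane is re-closed by etherification. The fallback sets out from 18.
- Zn(BH4)2 in Et2O at −78 °C should reduce the ketone under the same chelate control to the hydroxy-lactol F4.
- NaBH4 in MeOH is then added to the same flask and reduces the lactol through its open form to the (1S,2R,3S,4R)-triol F5.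
- TsCl in pyridine at 0 °C should sulfonylate only the primary hydroxyl, giving the mono-tosylate F6.
- NaH in THF closes the ring by 5-exo-tet Williamson displacement by the C7 alkoxide; the competing oxetane closure from the C7' alkoxide is disfavoured.

The route is rejoined at 20, and 19 is bypassed.

Step 12 (ketone reduction). Hydride may be delivered to the wrong carbonyl face if the zinc chelate is not the reacting species, giving the C7' epimer. Fallback: substrate control is replaced by catalyst control. The fallback sets out from 19 and uses the Corey–Bakshi–Shibata reduction: (S)-1-methyl-3,3-diphenyltetrahydro-1H,3H-pyrrolo[1,2-c][1,3,2]oxazaborole (10 mol%) with BH3·SMe2 in THF at −20 °C. With the aryl group as the large substituent this catalyst should give the (R)-carbinol, matched with the intrinsic bias of the substrate. It returns at 20 and makes no new compound.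

**Further compounds**

F1 | step 9 | (3aS,4R,5S,6aR)-3-[3,4-bis(benzyloxy)phenyl]-5-[4-(benzyloxy)-3-methoxyphenyl]-4-[(benzyloxy)methyl]-3a,4,5,6a-tetrahydrofuro[3,2-d]isoxazole (dipole added syn to the C4 substituent) | COc1cc([C@H]2O[C@@H]3ON=C(c4ccc(OCc5ccccc5)c(OCc5ccccc5)c4)[C@@H]3[C@@H]2COCc2ccccc2)ccc1OCc1ccccc1
F2 | step 9 | ketimine of the 8'-epimeric keto-lactol | COc1cc([C@H]2OC(O)[C@H](C(=N)c3ccc(OCc4ccccc4)c(OCc4ccccc4)c3)[C@@H]2COCc2ccccc2)ccc1OCc1ccccc1
F3 | step 9 | [3,4-bis(benzyloxy)phenyl][(3R,4R,5S)-5-[4-(benzyloxy)-3-methoxyphenyl]-4-[(benzyloxy)methyl]-2-hydroxytetrahydrofuran-3-yl]methanone (8'-epimeric keto-lactol) | COc1cc([C@H]2OC(O)[C@H](C(=O)c3ccc(OCc4ccccc4)c(OCc4ccccc4)c3)[C@@H]2COCc2ccccc2)ccc1OCc1ccccc1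
F4 | step 11 | (3R,4R,5S)-5-[4-(benzyloxy)-3-methoxyphenyl]-3-[(R)-[3,4-bis(benzyloxy)phenyl](hydroxy)methyl]-4-[(benzyloxy)methyl]tetrahydrofuran-2-ol (hydroxy-lactol) | COc1cc([C@H]2OC(O)[C@@H]([C@@H](O)c3ccc(OCc4ccccc4)c(OCc4ccccc4)c3)[C@@H]2COCc2ccccc2)ccc1OCc1ccccc1
F5 | step 11 | (1S,2R,3S,4R)-1-[4-(benzyloxy)-3-methoxyphenyl]-4-[3,4-bis(benzyloxy)phenyl]-2-[(benzyloxy)methyl]-3-(hydroxymethyl)butane-1,4-diol | COc1cc([C@@H](O)[C@@H](COCc2ccccc2)[C@@H](CO)[C@@H](O)c2ccc(OCc3ccccc3)c(OCc3ccccc3)c2)ccc1OCc1ccccc1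
F6 | step 11 | primary (C9') 4-methylbenzenesulfonate of triol F5 | COc1cc([C@@H](O)[C@@H](COCc2ccccc2)[C@@H](COS(=O)(=O)c2ccc(C)cc2)[C@@H](O)c2ccc(OCc3ccccc3)c(OCc3ccccc3)c2)ccc1OCc1ccccc1
F0 | step 12 | none | none
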